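**Retrosynthetic overview**
- Target ⇐ aryl silyl ether of the same ketone ⇐ oxidation of a 9'-carbinol made by α-selective prenylation (C9'–C10' bond) of an (8'S)-α-methyl aldehyde.
- The (8'S) centre ⇐ hydroxyl-directed asymmetric hydrogenation of a terminal (E)-allylic alcohol, itself from allylic oxidation of the terminal isopropylidene of a farnesyl-derived chroman.
- Chroman ring (the only ring formed; the benzene ring is bought) ⇐ tocopherol-cyclase-like, enantioselective proton-initiated 6-endo O-cyclisation of a 2-farnesylphenol, which sets C2 (R) and at the same time caps the phenol.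
- 2-Farnesylphenol ⇐ ortho-C-farnesylation of mono-silylated methylhydroquinone with (2E,6E)-farnesyl bromide.

Assumption: (2E,6E)-farnesyl bromide is bought, the enantiomer of the chiral acid in step 3 is chosen so that the (2R) chroman is formed, and for the other catalyst-controlled step (5) the antipode named is the one expected to give the drawn configuration; the mirror-image catalyst is used there if the first run shows the opposite sense.

**Route**

Step 1
Reactants: 1 2-methylbenzene-1,4-diol (methylhydroquinone)
Product: 2 2-methyl-4-[(triisopropylsilyl)oxy]phenol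
Conditions: TIPSCl (1.0 equiv), imidazole, DMF, 0 °C to rt
Reagents that add atoms: triisopropylsilyl chloride, CC(C)[Si](Cl)(C(C)C)C(C)C
Why: Imidazole-mediated O-silylation; the bulky TIPS group goes on the 4-OH, which has no ortho substituent, in preference to the 1-OH next to the methyl group, and limiting TIPSCl keeps bis-silylation low.

Step 2
Reactants: 2 2-methyl-4-[(triisopropylsilyl)oxy]phenol; 3 (2E,6E)-farnesyl bromide
Product: 5 2-methyl-4-[(triisopropylsilyl)oxy]-6-[(2E,6E)-3,7,11-trimethyldodeca-2,6,10-trien-1-yl]phenol, via sodium aryloxide 4 (not isolated)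
Conditions: NaH (1.05 equiv), toluene, 0 °C to rt; then 3, rt, 24 h
Reagents that add atoms: none
Why: Ortho-selective C-allylation of a sodium phenoxide in a non-polar solvent (phenoxide C-alkylation): the tight ion pair disfavours O-alkylation, the para position is blocked and only one ortho position is free, and SN2 attack at the primary allylic carbon keeps both E alkenes.

Step 3
Reactants: 5 2-methyl-4-[(triisopropylsilyl)oxy]-6-[(2E,6E)-3,7,11-trimethyldodeca-2,6,10-trien-1-yl]phenol
Product: 6 (2R)-2-[(3E)-4,8-dimethylnona-3,7-dien-1-yl]-2,8-dimethyl-6-[(triisopropylsilyl)oxy]chromane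
Conditions: IDPi (confined BINOL-derived N-triflyl imidodiphosphorimidate Brønsted acid, 5 mol %, the enantiomer that gives the (2R) product), cyclohexane, 30 °C
Reagents that add atoms: none
Why: Proposed new method: tocopherol-cyclase-type proton-initiated 6-endo hydroalkoxylation, in which the confined chiral acid, hydrogen-bonded to the phenol, protonates C2' of the only alkene with an internal nucleophile in reach while the phenol oxygen closes on the developing tertiary cation at C3' in a concerted asynchronous chair-like transition state, the chiral pocket telling the methyl from the homogeranyl branch to set C2 as R and the two distal alkenes being protonated only reversibly; the closest known reaction type is the IDPi-catalysed asymmetric intramolecular hydroalkoxylation of unactivated alkenes (and the cyclase reaction itself).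

Step 4
Reactants: 6 (2R)-2-[(3E)-4,8-dimethylnona-3,7-dien-1-yl]-2,8-dimethyl-6-[(triisopropylsilyl)oxy]chromane
Product: 7 (2E,6E)-9-[(2R)-2,8-dimethyl-6-[(triisopropylsilyl)oxy]chroman-2-yl]-2,6-dimethylnona-2,6-dien-1-ol
Conditions: SeO2 (0.3 equiv), t-BuOOH (3 equiv), salicylic acid (0.1 equiv), CH2Cl2, 0 °C to rt, stopped at about 70 % conversion
Reagents that add atoms: selenium dioxide, O=[Se]=O (catalytic, hands over the O atom); tert-butyl hydroperoxide, CC(C)(C)OO (stoichiometric oxidant that restores SeO2)
Why: Sharpless–Umbreit allylic oxidation (ene reaction, then [2,3]-sigmatropic shift) goes to the E-methyl of the terminal isopropylidene, the most accessible ene partner, and gives the (E)-allylic alcohol, while both aryl oxygens are capped as ring ether and silyl ether.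

Step 5
Reactants: 7 (2E,6E)-9-[(2R)-2,8-dimethyl-6-[(triisopropylsilyl)oxy]chroman-2-yl]-2,6-dimethylnona-2,6-dien-1-ol
Product: 8 (2S,6E)-9-[(2R)-2,8-dimethyl-6-[(triisopropylsilyl)oxy]chroman-2-yl]-2,6-dimethylnon-6-en-1-ol
Conditions: Ru(OAc)2[(S)-BINAP] (1 mol %), H2 (100 atm), MeOH/CH2Cl2 9:1, rt
Reagents that add atoms: none
Why: Noyori hydroxyl-directed asymmetric hydrogenation: the Ru–BINAP dicarboxylate reduces only the alkene that chelates through the allylic OH (the isolated 3',4'-alkene is left, as the 6,7-alkene of geraniol is) and delivers H2 to one face to set C8' as S, by analogy with geraniol to citronellol and tiglic acid to 2-methylbutanoic acid.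

Step 6
Reactants: 8 (2S,6E)-9-[(2R)-2,8-dimethyl-6-[(triisopropylsilyl)oxy]chroman-2-yl]-2,6-dimethylnon-6-en-1-ol
Product: 9 (2S,6E)-9-[(2R)-2,8-dimethyl-6-[(triisopropylsilyl)oxy]chroman-2-yl]-2,6-dimethylnon-6-enal
Conditions: Dess–Martin periodinane, pyridine, CH2Cl2, 0 °C; used at once
Reagents that add atoms: none
Why: Dess–Martin oxidation, buffered and cold, gives the α-methyl aldehyde without epimerisation and leaves the alkene and the aryl silyl ether alone.

Step 7
Reactants: 9 (2S,6E)-9-[(2R)-2,8-dimethyl-6-[(triisopropylsilyl)oxy]chroman-2-yl]-2,6-dimethylnon-6-enal; 10 1-chloro-3-methylbut-2-ene (prenyl chloride)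
Product: 12 (6S,10E)-13-[(2R)-2,8-dimethyl-6-[(triisopropylsilyl)oxy]chroman-2-yl]-2,6,10-trimethyltrideca-2,10-dien-5-ol (C5 epimer mixture), via prenylbarium chloride 11 (not isolated)
Conditions: BaI2, lithium biphenylide (2 equiv), THF, rt (gives active Ba); 10, –78 °C; then 9, –78 °C; aq NH4Cl
Reagents that add atoms: none
Why: Yamamoto allylbarium addition: prenylbarium chloride, unlike the Mg, Zn, B or Cr reagents, attacks the aldehyde through its unsubstituted α-carbon at –78 °C to give the linear prenyl carbinol, the fast cold addition leaves C8' intact, and the new carbinol centre is removed in the next step.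

Step 8
Reactants: 12 (6S,10E)-13-[(2R)-2,8-dimethyl-6-[(triisopropylsilyl)oxy]chroman-2-yl]-2,6,10-trimethyltrideca-2,10-dien-5-ol
Product: 13 (6S,10E)-13-[(2R)-2,8-dimethyl-6-[(triisopropylsilyl)oxy]chroman-2-yl]-2,6,10-trimethyltrideca-2,10-dien-5-one
Conditions: Dess–Martin periodinane, pyridine, CH2Cl2, 0 °C to rt
Reagents that add atoms: none
Why: Dess–Martin oxidation of the homoallylic alcohol under pyridine buffer gives the β,γ-unsaturated ketone without moving the alkene into conjugation or epimerising C8'.

Step 9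
Reactants: 13 (6S,10E)-13-[(2R)-2,8-dimethyl-6-[(triisopropylsilyl)oxy]chroman-2-yl]-2,6,10-trimethyltrideca-2,10-dien-5-one
Product: 14 (6S,10E)-13-[(2R)-6-hydroxy-2,8-dimethylchroman-2-yl]-2,6,10-trimethyltrideca-2,10-dien-5-one (target)
Conditions: TBAF (1.1 equiv), AcOH (1.1 equiv), THF, 0 °C, 20 min
Reagents that add atoms: none
Why: Fluoride cleavage of the aryl silyl ether (desilylation, driven by the Si–F bond) is fast at 0 °C, and the acetic acid buffer keeps the medium from epimerising C8' or shifting the β,γ-alkene.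

**Compound list**
1 | 2-methylbenzene-1,4-diol (methylhydroquinone) | Cc1cc(O)ccc1O | starting material
2 | 2-methyl-4-[(triisopropylsilyl)oxy]phenol | Cc1cc(O[Si](C(C)C)(C(C)C)C(C)C)ccc1O | intermediate
3 | (2E,6E)-1-bromo-3,7,11-trimethyldodeca-2,6,10-triene (farnesyl bromide) | CC(C)=CCC/C(C)=C/CC/C(C)=C/CBr | starting material
4 | sodium 2-methyl-4-[(triisopropylsilyl)oxy]phenoxide | Cc1cc(O[Si](C(C)C)(C(C)C)C(C)C)ccc1[O-].[Na+] | intermediate (not isolated)
5 | 2-methyl-4-[(triisopropylsilyl)oxy]-6-[(2E,6E)-3,7,11-trimethyldodeca-2,6,10-trien-1-yl]phenol | CC(C)=CCC/C(C)=C/CC/C(C)=C/Cc1cc(O[Si](C(C)C)(C(C)C)C(C)C)cc(C)c1O | intermediate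
6 | (2R)-2-[(3E)-4,8-dimethylnona-3,7-dien-1-yl]-2,8-dimethyl-6-[(triisopropylsilyl)oxy]chromane | CC(C)=CCC/C(C)=C/CC[C@]1(C)CCc2cc(O[Si](C(C)C)(C(C)C)C(C)C)cc(C)c2O1 | intermediate
7 | (2E,6E)-9-[(2R)-2,8-dimethyl-6-[(triisopropylsilyl)oxy]chroman-2-yl]-2,6-dimethylnona-2,6-dien-1-ol | OC/C(C)=C/CC/C(C)=C/CC[C@]1(C)CCc2cc(O[Si](C(C)C)(C(C)C)C(C)C)cc(C)c2O1 | intermediate
8 | (2S,6E)-9-[(2R)-2,8-dimethyl-6-[(triisopropylsilyl)oxy]chroman-2-yl]-2,6-dimethylnon-6-en-1-ol | OC[C@@H](C)CCC/C(C)=C/CC[C@]1(C)CCc2cc(O[Si](C(C)C)(C(C)C)C(C)C)cc(C)c2O1 | intermediate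
9 | (2S,6E)-9-[(2R)-2,8-dimethyl-6-[(triisopropylsilyl)oxy]chroman-2-yl]-2,6-dimethylnon-6-enal | O=C[C@@H](C)CCC/C(C)=C/CC[C@]1(C)CCc2cc(O[Si](C(C)C)(C(C)C)C(C)C)cc(C)c2O1 | intermediate
10 | 1-chloro-3-methylbut-2-ene (prenyl chloride) | CC(C)=CCCl | starting material
11 | prenylbarium chloride | CC(C)=CC[Ba]Cl | intermediate (not isolated)
12 | (6S,10E)-13-[(2R)-2,8-dimethyl-6-[(triisopropylsilyl)oxy]chroman-2-yl]-2,6,10-trimethyltrideca-2,10-dien-5-ol (C5 epimer mixture) | CC(C)=CCC(O)[C@@H](C)CCC/C(C)=C/CC[C@]1(C)CCc2cc(O[Si](C(C)C)(C(C)C)C(C)C)cc(C)c2O1 | intermediate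
13 | (6S,10E)-13-[(2R)-2,8-dimethyl-6-[(triisopropylsilyl)oxy]chroman-2-yl]-2,6,10-trimethyltrideca-2,10-dien-5-one | CC(C)=CCC(=O)[C@@H](C)CCC/C(C)=C/CC[C@]1(C)CCc2cc(O[Si](C(C)C)(C(C)C)C(C)C)cc(C)c2O1 | intermediate
14 | (6S,10E)-13-[(2R)-6-hydroxy-2,8-dimethylchroman-2-yl]-2,6,10-trimethyltrideca-2,10-dien-5-one | CC(C)=CCC(=O)[C@@H](C)CCC/C(C)=C/CC[C@]1(C)CCc2cc(O)cc(C)c2O1 | target

**Count**
Total steps: 9. Longest linear sequence: 9 (1 to 14).

**Steps most likely to fail, with fallbacks**

Step 3 (enantioselective ring closure; no direct precedent for a phenol on a trisubstituted alkene in a polyene). The fallback sets out from 5 and comes back at 6. Phenol 5 is closed with an achiral acid (p-TsOH·H2O 10 mol %, toluene, 60 °C, the classical chromanol closure of prenylated quinols) to the racemic chroman F1. The enantiomers are then separated by preparative SFC on a cellulose carbamate phase, and the (2R) enantiomer is 6. Enantiocontrol is thus moved from catalysis to resolution.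

Step 5 (enantioselectivity of Ru–BINAP on a 2-methyl-2-alken-1-ol is less documented than for geraniol-type substrates, and the two product diastereomers cannot be separated). The fallback sets out from 7 and comes back at 8. Alcohol 7 is oxidised with MnO2 in CH2Cl2 to the (E)-2-methyl enal F2. F2 is reduced at the C=C bond by an ene-reductase of the Old Yellow Enzyme family (screened for the S product) in the presence of an alcohol dehydrogenase, catalytic NADP+ and i-PrOH in phosphate buffer at pH 7 and 30 °C. The saturated aldehyde is reduced in the same pot before it can racemise, giving 8. The stereocentre is then set by a biocatalytic conjugate reduction in place of a metal-catalysed hydrogenation.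

Step 7 (α- versus γ-attack of the prenyl metal, and handling of active barium). The fallback sets out from 9 and comes back at 12. Aldehyde 9 is treated with allylmagnesium bromide in THF at –78 °C, where no regiochemical question arises, to give the allyl carbinol F3. Cross-metathesis of F3 in neat 2-methyl-2-butene with Grubbs second-generation catalyst (3 mol %, rt) turns the terminal vinyl group into the dimethylvinyl group and gives 12. The internal trisubstituted alkene is expected to be inert under these conditions.

**Further compounds**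
F1 | step 3 | racemic 2-[(3E)-4,8-dimethylnona-3,7-dien-1-yl]-2,8-dimethyl-6-[(triisopropylsilyl)oxy]chromane | CC(C)=CCC/C(C)=C/CCC1(C)CCc2cc(O[Si](C(C)C)(C(C)C)C(C)C)cc(C)c2O1
F2 | step 5 | (2E,6E)-9-[(2R)-2,8-dimethyl-6-[(triisopropylsilyl)oxy]chroman-2-yl]-2,6-dimethylnona-2,6-dienal | O=C/C(C)=C/CC/C(C)=C/CC[C@]1(C)CCc2cc(O[Si](C(C)C)(C(C)C)C(C)C)cc(C)c2O1
F3 | step 7 | (5S,9E)-12-[(2R)-2,8-dimethyl-6-[(triisopropylsilyl)oxy]chroman-2-yl]-5,9-dimethyldodeca-1,9-dien-4-ol (C4 epimer mixture) | C=CCC(O)[C@@H](C)CCC/C(C)=C/CC[C@]1(C)CCc2cc(O[Si](C(C)C)(C(C)C)C(C)C)cc(C)c2O1
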